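**Plan**
1. Retrosynthesis: the C15 oxidation and C16 reduction, then C13–C16 (ring D), C8–C15 (propargylation), C8–C14 with C9–C11 (ring C, Diels–Alder), then C9–C10, the C20–O–C7 ester link and C10–C20 (spiro-lactone), and last C2=C3 with C4–C5 (ring A).
2. Forward: ring A arises first, in one flask, from isobutyraldehyde and ethyl 4-oxopent-2-enoate (Michael addition, then aldol condensation C2 onto C3); the lactone is then spiro-fused at C10, ring C is annulated on its C8=C9 bond, and ring D is closed from C8 to C13.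
3. Enabling feature: in ring A, C3 lies next to the quaternary gem-dimethyl carbon C4 and C1 is a ketone flanked by C10; the open precursor therefore holds a non-enolisable aldehyde (C3) and a methyl ketone (C2) that can close only to the six-membered enone.
4. Stereochemistry: C5 comes from the chiral amine catalyst in the Michael step; C10 (attack anti to the C5 side chain), C9 and C8 (diene anti to C5, alkylation anti to C10), C13 (bridging) and C16 (exo protonation) are relayed from it.
5. Helpers: C6 is carried as an ester to activate the acceptor and is reduced later; an allyl ester on C8 activates the dienophile and is excised; a phenylthio group steers the diene and is removed by SmI2; the C1 ketone is masked as an allylic alcohol during the SmI2 step.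

Key step: step 1

Remark: atom numbers C1–C20 in names follow ent-kaurane numbering of the target (ring A: C1–C5, C10; lactone: C10–C20–O–C7–C8–C9; ring C: C8, C9, C11–C14; ring D: C8, C14, C13, C16, C15; C6 is the CH2OH carbon, C17 the methyl on C16).
Of the pseudoenantiomeric quinine- and quinidine-derived primary amines, the one that gives the (S)-configured Michael adduct 3 is used in step 1.

**Step 1**
Reactants: 1 isobutyraldehyde; 2 ethyl (E)-4-oxopent-2-enoate
Product: 5 ethyl (1S)-2,2-dimethyl-5-oxocyclohex-3-ene-1-carboxylate, via Michael adduct 3 (not isolated), via aldol 4 (not isolated)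
Conditions: 9-amino-9-deoxy-epi-quinine or 9-amino-9-deoxy-epi-quinidine (20 mol %, using the one that gives the (S) adduct), PhCO2H (40 mol %), toluene, 40 °C; then p-TsOH·H2O (30 mol %), reflux, Dean–Stark
Reagents that add atoms: none
Why: The primary amine condenses with 1 to an enamine that adds to C5 of 2, the carbon β to the ketone, while the protonated quinuclidine binds the acceptor, giving Michael adduct 3; acid then enolises the methyl ketone towards C2, which attacks the C3 aldehyde, and aldol 4 loses water to the conjugated enone. The closest known reaction type is the amine-mediated Robinson-type annulation of isobutyraldehyde with methyl vinyl ketone to 4,4-dimethylcyclohex-2-enone, joined here to an enamine Michael addition of an α-branched aldehyde to a doubly activated olefin. Ring A closes by a 6-(enolendo)-exo-trig aldol addition of C2 to C3. The only lasting stereocentre, C5, is set in the Michael step under catalyst control, and the C3 carbinol centre of 4 is lost on dehydration. The step needs regioselective conjugate addition, secured by the ketone being the stronger activating group so that attack occurs at the ester-bearing carbon, and a single aldol mode, secured by quaternary C4, which leaves the aldehyde without α-hydrogens, and by the fact that closure through C10 would give a four-membered ring.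

**Step 2**
Reactants: 5 ethyl (1S)-2,2-dimethyl-5-oxocyclohex-3-ene-1-carboxylate
Product: 6 (5S)-5-(hydroxymethyl)-4,4-dimethylcyclohex-2-en-1-ol (C1 epimers)
Conditions: DIBAL-H (3.5 equiv), CH2Cl2, −78 → 0 °C; aq. Rochelle salt
Reagents that add atoms: none
Why: DIBAL-H reduction should take the ester to the primary alcohol and the enone carbonyl to the allylic alcohol by 1,2-hydride delivery, leaving C5 untouched, while the new C1 carbinol centre is of no consequence because it is re-oxidised in step 4.

**Step 3**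
Reactants: 6 (5S)-5-(hydroxymethyl)-4,4-dimethylcyclohex-2-en-1-ol
Product: 7 (5S)-5-({[tert-butyl(diphenyl)silyl]oxy}methyl)-4,4-dimethylcyclohex-2-en-1-ol (C1 epimers)
Conditions: TBDPSCl (1.05 equiv), imidazole, CH2Cl2, 0 °C
Reagents that add atoms: tert-butyl(chloro)diphenylsilane (CC(C)(C)[Si](Cl)(c1ccccc1)c1ccccc1)
Why: Silyl ether formation with the bulky chlorosilane is expected to select the primary hydroxyl over the hindered secondary allylic one.

**Step 4**
Reactants: 7 (5S)-5-({[tert-butyl(diphenyl)silyl]oxy}methyl)-4,4-dimethylcyclohex-2-en-1-ol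
Product: 8 (5S)-5-({[tert-butyl(diphenyl)silyl]oxy}methyl)-4,4-dimethylcyclohex-2-en-1-one
Conditions: MnO2 (excess), CH2Cl2, rt
Reagents that add atoms: none
Why: MnO2 oxidation of the allylic alcohol restores the enone that is needed for enolate chemistry at C10.

**Step 5**
Reactants: 8 (5S)-5-({[tert-butyl(diphenyl)silyl]oxy}methyl)-4,4-dimethylcyclohex-2-en-1-one
Product: 10 (5S)-5-({[tert-butyl(diphenyl)silyl]oxy}methyl)-4,4-dimethyl-6-{[(triethylsilyl)oxy]methyl}cyclohex-2-en-1-one (C6 epimers), via aldol 9 (not isolated)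
Conditions: LDA, THF, −78 °C; CH2O (gas from cracked paraformaldehyde), −78 °C; then Et3SiCl, −78 → 0 °C
Reagents that add atoms: formaldehyde (C=O); chlorotriethylsilane (CC[Si](Cl)(CC)CC)
Why: LDA can deprotonate only C10 of this enone (C2 is vinylic, C4 quaternary), the lithium enolate should undergo aldol addition to monomeric formaldehyde, and silylation of the aldolate in the same flask prevents retro-aldol cleavage, the C10 configuration being irrelevant because this centre is enolised again in step 7.

**Step 6**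
Reactants: 11 diallyl malonate
Product: 12 diallyl 2-(ethoxymethylidene)malonate
Conditions: HC(OEt)3, Ac2O, ZnCl2 (cat.), 130 °C
Reagents that add atoms: triethyl orthoformate (CCOC(OCC)OCC)
Why: Condensation of a malonate with triethyl orthoformate in acetic anhydride is the standard preparation of alkoxymethylidene malonates.

**Step 7**
Reactants: 10 triethylsilyl ether (C6 epimers); 12 diallyl 2-(ethoxymethylidene)malonate
Product: 13 diallyl 2-{[(1S,6R)-6-({[tert-butyl(diphenyl)silyl]oxy}methyl)-5,5-dimethyl-2-oxo-1-{[(triethylsilyl)oxy]methyl}cyclohex-3-en-1-yl]methylidene}malonate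
Conditions: LDA, THF, −78 °C; then 12, −78 → −20 °C; aq. NH4Cl
Reagents that add atoms: none
Why: Conjugate addition–elimination of a ketone lithium enolate to an alkoxymethylidene malonate forms the C9–C10 bond, and the acceptor should approach C10 anti to the neighbouring C5 silyloxymethyl group, so that C9 ends trans to C6 and the quaternary centre has the target configuration.

**Step 8**
Reactants: 13 alkylidene malonate
Product: 15 allyl (6S,7R)-7-({[tert-butyl(diphenyl)silyl]oxy}methyl)-8,8-dimethyl-3,11-dioxo-2-oxaspiro[5.5]undeca-4,9-diene-4-carboxylate, via hydroxy diester 14 (not isolated)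
Conditions: AcOH–THF–H2O (3:1:1), rt; then CSA (cat.), toluene, 80 °C
Reagents that add atoms: none
Why: Mild acid should cleave the triethylsilyl ether but not the tert-butyldiphenylsilyl ether, and the freed C20 hydroxyl lactonises by acid-catalysed transesterification onto the ester cis to C10, giving the spiro δ-lactone whose C8=C9 bond is doubly activated.

**Step 9**
Reactants: 16 1-(phenylthio)propan-2-one
Product: 17 3-(phenylthio)but-3-en-2-one
Conditions: (CH2O)n, N-methylanilinium trifluoroacetate, THF, reflux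
Reagents that add atoms: formaldehyde as paraformaldehyde (C=O)
Why: Acid-mediated Mannich condensation followed by amine elimination (α-methylenation) should occur at the more acidic sulfur-bearing methylene.

**Step 10**
Reactants: 17 3-(phenylthio)but-3-en-2-one
Product: 18 tert-butyl(dimethyl){[3-(phenylthio)buta-1,3-dien-2-yl]oxy}silane
Conditions: TBSOTf, Et3N, CH2Cl2, 0 °C; used at once
Reagents that add atoms: tert-butyldimethylsilyl triflate (CC(C)(C)[Si](C)(C)OS(=O)(=O)C(F)(F)F)
Why: Soft enolisation of the methyl ketone with silyl triflate and amine gives the 2-silyloxy diene.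

**Step 11**
Reactants: 15 spiro ene-lactone allyl ester; 18 2-silyloxy-3-(phenylthio)butadiene
Product: 19 Diels–Alder adduct (5R,8S,9S,10S) with ring C fused at C8–C9 and carrying 8-allyloxycarbonyl plus 13-(tert-butyldimethylsilyloxy)-12-(phenylthio)-12-ene
Conditions: toluene, BHT (cat.), 110 °C, sealed tube
Reagents that add atoms: none
Why: In this thermal Diels–Alder reaction of a 2-silyloxy-3-arylthio diene with an alkylidene malonate-type dienophile, the diene terminus next to the sulfur-bearing carbon should bond to the electrophilic C9 (sulfur-directed regiochemistry, which places oxygen on C13), and the diene should add to the face of C8=C9 anti to the C5 side of ring A, setting C9 and, by suprafacial addition, C8 with the ester cis to H9.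

**Step 12**
Reactants: 19 Diels–Alder adduct
Product: 21 decarboxylated tricyclic lactone (5R,9R,10S; C8–H epimers), via acid 20 (not isolated)
Conditions: Pd(PPh3)4 (5 mol %), morpholine, THF, rt; then toluene, 100 °C
Reagents that add atoms: none
Why: Pd(PPh3)4-catalysed allyl transfer to morpholine (Tsuji–Trost deallylation) frees the malonic half-acid, which decarboxylates on heating, the C8 configuration being of no consequence since it is set in step 13.

**Step 13**
Reactants: 21 decarboxylated tricyclic lactone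
Product: 22 8-propargyl lactone (5R,8S,9S,10S)
Conditions: LDA, THF–HMPA, −78 °C; propargyl bromide, −78 → −40 °C
Reagents that add atoms: propargyl bromide (C#CCBr)
Why: Alkylation of the lactone lithium enolate should occur on the face of C8 syn to H9 and anti to the quaternary C10, giving the cis-fused quaternary centre with the propargyl group axial on ring C, while the ring A enone has no enolisable hydrogen.

**Step 14**
Reactants: 22 8-propargyl lactone
Product: 24 12-(phenylthio)-13-ketone bearing the 1-hydroxy-2-ene ring A (C1 epimers; C12 epimers), via allylic alcohol 23 (not isolated)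
Conditions: NaBH4, CeCl3·7H2O, MeOH–THF, −78 °C; then 1 M HCl, THF, 0 °C
Reagents that add atoms: none
Why: Luche 1,2-reduction masks the ring A enone as the allylic alcohol before the electron-transfer step, and dilute acid then hydrolyses the silyl enol ether to the C13 ketone without touching the tert-butyldiphenylsilyl ether.

**Step 15**
Reactants: 24 12-(phenylthio)-13-ketone
Product: 26 tetracyclic 16-methylidene 1,13-diol (5R,8S,9S,10S,13S; C1 epimers), via ketone 25 (not isolated)
Conditions: SmI2 (6 equiv), HMPA, t-BuOH, THF, −78 °C → rt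
Reagents that add atoms: none
Why: SmI2 should first cleave the C12–S bond of the α-arylthio ketone and then reduce the C13 ketone to a ketyl radical that closes ring D by 5-exo-dig addition to the alkyne (ketyl–alkyne reductive cyclisation), the axial propargyl group allowing only the bridged mode so that C13 carries the bridgehead hydroxyl as in the target.

**Step 16**
Reactants: 26 tetracyclic 16-methylidene 1,13-diol
Product: 27 16-methylidene 1,13,15-triol (C1 epimers; C15 epimers)
Conditions: SeO2 (0.5 equiv), t-BuOOH, CH2Cl2, rt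
Reagents that add atoms: selenium dioxide (O=[Se]=O); tert-butyl hydroperoxide (CC(C)(C)OO)
Why: SeO2-mediated allylic hydroxylation (ene reaction, then [2,3]-shift) can occur only at C15, the single allylic C–H position of the exocyclic alkene.

**Step 17**
Reactants: 27 16-methylidene 1,13,15-triol
Product: 28 13-hydroxy-1,15-dioxo-2,16-diene (bis-enone)
Conditions: Dess–Martin periodinane, CH2Cl2, rt
Reagents that add atoms: none
Why: Dess–Martin oxidation converts both secondary allylic alcohols (C1 and C15) into enones and leaves the tertiary C13 hydroxyl untouched.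

**Step 18**
Reactants: 28 bis-enone
Product: 29 6-O-tert-butyldiphenylsilyl ether of the target (5R,8S,9S,10S,13S,16R)
Conditions: [(Ph3P)CuH]6 (0.2 equiv), H2O (2 equiv), toluene, −20 → 0 °C
Reagents that add atoms: none
Why: Copper hydride conjugate reduction is expected to occur at the unhindered exocyclic methylene C17 much faster than at the neopentyl C3 of the ring A enone, and protonation of the copper enolate from the exo face (the side of the one-carbon bridge C14) should give the 16R methyl ketone under kinetic control.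

**Step 19**
Reactants: 29 silyl ether of the target
Product: 30 target CNP0533761.1 (5R,8S,9S,10S,13S,16R)
Conditions: HF·pyridine, THF–pyridine, 0 °C → rt
Reagents that add atoms: none
Why: Fluoride-mediated Si–O cleavage under mildly acidic conditions frees the C6 hydroxyl without epimerising C16 or opening the β-hydroxy ketone.

**Compound list**
1 | isobutyraldehyde | CC(C)C=O | starting material
2 | ethyl (E)-4-oxopent-2-enoate | CCOC(=O)/C=C/C(C)=O | starting material
3 | ethyl (2S)-2-(2-methyl-1-oxopropan-2-yl)-4-oxopentanoate | CCOC(=O)[C@@H](CC(C)=O)C(C)(C)C=O | intermediate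
4 | ethyl (1S)-3-hydroxy-2,2-dimethyl-5-oxocyclohexane-1-carboxylate (C3 epimers) | CCOC(=O)[C@H]1CC(=O)CC(O)C1(C)C | intermediate
5 | ethyl (1S)-2,2-dimethyl-5-oxocyclohex-3-ene-1-carboxylate | CCOC(=O)[C@H]1CC(=O)C=CC1(C)C | intermediate
6 | (5S)-5-(hydroxymethyl)-4,4-dimethylcyclohex-2-en-1-ol (C1 epimers) | OC[C@H]1CC(O)C=CC1(C)C | intermediate
7 | (5S)-5-({[tert-butyl(diphenyl)silyl]oxy}methyl)-4,4-dimethylcyclohex-2-en-1-ol (C1 epimers) | CC(C)(C)[Si](OC[C@H]1CC(O)C=CC1(C)C)(c1ccccc1)c1ccccc1 | intermediate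
8 | (5S)-5-({[tert-butyl(diphenyl)silyl]oxy}methyl)-4,4-dimethylcyclohex-2-en-1-one | CC(C)(C)[Si](OC[C@H]1CC(=O)C=CC1(C)C)(c1ccccc1)c1ccccc1 | intermediate
9 | (5S)-5-({[tert-butyl(diphenyl)silyl]oxy}methyl)-6-(hydroxymethyl)-4,4-dimethylcyclohex-2-en-1-one (C6 epimers) | CC(C)(C)[Si](OC[C@H]1C(CO)C(=O)C=CC1(C)C)(c1ccccc1)c1ccccc1 | intermediate
10 | (5S)-5-({[tert-butyl(diphenyl)silyl]oxy}methyl)-4,4-dimethyl-6-{[(triethylsilyl)oxy]methyl}cyclohex-2-en-1-one (C6 epimers) | CC(C)(C)[Si](OC[C@H]1C(CO[Si](CC)(CC)CC)C(=O)C=CC1(C)C)(c1ccccc1)c1ccccc1 | intermediate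
11 | diallyl malonate | C=CCOC(=O)CC(=O)OCC=C | starting material
12 | diallyl 2-(ethoxymethylidene)malonate | CCOC=C(C(=O)OCC=C)C(=O)OCC=C | intermediate
13 | diallyl 2-{[(1S,6R)-6-({[tert-butyl(diphenyl)silyl]oxy}methyl)-5,5-dimethyl-2-oxo-1-{[(triethylsilyl)oxy]methyl}cyclohex-3-en-1-yl]methylidene}malonate | O=C1C=CC(C)(C)[C@@H](CO[Si](c2ccccc2)(c2ccccc2)C(C)(C)C)[C@]1(CO[Si](CC)(CC)CC)C=C(C(=O)OCC=C)C(=O)OCC=C | intermediate
14 | diallyl 2-{[(1S,6R)-6-({[tert-butyl(diphenyl)silyl]oxy}methyl)-1-(hydroxymethyl)-5,5-dimethyl-2-oxocyclohex-3-en-1-yl]methylidene}malonate | O=C1C=CC(C)(C)[C@@H](CO[Si](c2ccccc2)(c2ccccc2)C(C)(C)C)[C@]1(CO)C=C(C(=O)OCC=C)C(=O)OCC=C | intermediate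
15 | allyl (6S,7R)-7-({[tert-butyl(diphenyl)silyl]oxy}methyl)-8,8-dimethyl-3,11-dioxo-2-oxaspiro[5.5]undeca-4,9-diene-4-carboxylate | O=C1C=CC(C)(C)[C@@H](CO[Si](c2ccccc2)(c2ccccc2)C(C)(C)C)[C@@]13COC(=O)C(C(=O)OCC=C)=C3 | intermediate
16 | 1-(phenylthio)propan-2-one | CC(=O)CSc1ccccc1 | starting material
17 | 3-(phenylthio)but-3-en-2-one | CC(=O)C(=C)Sc1ccccc1 | intermediate
18 | tert-butyl(dimethyl){[3-(phenylthio)buta-1,3-dien-2-yl]oxy}silane | C=C(O[Si](C)(C)C(C)(C)C)C(=C)Sc1ccccc1 | intermediate
19 | Diels–Alder adduct (5R,8S,9S,10S): ring A enone, spiro-lactone, ring C with 8-allyloxycarbonyl, 13-silyloxy-12-(phenylthio)-12-ene | C=CCOC(=O)[C@]23CC(O[Si](C)(C)C(C)(C)C)=C(Sc4ccccc4)C[C@H]2[C@]1(COC3=O)C(=O)C=CC(C)(C)[C@H]1CO[Si](c1ccccc1)(c1ccccc1)C(C)(C)C | intermediate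
20 | C8 carboxylic acid of 19 (5R,8S,9S,10S) | OC(=O)[C@]23CC(O[Si](C)(C)C(C)(C)C)=C(Sc4ccccc4)C[C@H]2[C@]1(COC3=O)C(=O)C=CC(C)(C)[C@H]1CO[Si](c1ccccc1)(c1ccccc1)C(C)(C)C | intermediate
21 | decarboxylated tricyclic lactone (5R,9R,10S; C8–H epimers) | C23CC(O[Si](C)(C)C(C)(C)C)=C(Sc4ccccc4)C[C@H]2[C@]1(COC3=O)C(=O)C=CC(C)(C)[C@H]1CO[Si](c1ccccc1)(c1ccccc1)C(C)(C)C | intermediate
22 | 8-propargyl lactone (5R,8S,9S,10S) | C#CC[C@]23CC(O[Si](C)(C)C(C)(C)C)=C(Sc4ccccc4)C[C@H]2[C@]1(COC3=O)C(=O)C=CC(C)(C)[C@H]1CO[Si](c1ccccc1)(c1ccccc1)C(C)(C)C | intermediate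
23 | C1 allylic alcohol of 22 (C1 epimers) | C#CC[C@]23CC(O[Si](C)(C)C(C)(C)C)=C(Sc4ccccc4)C[C@H]2[C@]1(COC3=O)C(O)C=CC(C)(C)[C@H]1CO[Si](c1ccccc1)(c1ccccc1)C(C)(C)C | intermediate
24 | 12-(phenylthio)-13-ketone with 1-hydroxy-2-ene ring A (C1 and C12 epimers) | C#CC[C@]23CC(=O)C(Sc4ccccc4)C[C@H]2[C@]1(COC3=O)C(O)C=CC(C)(C)[C@H]1CO[Si](c1ccccc1)(c1ccccc1)C(C)(C)C | intermediate
25 | 13-ketone with 8-propargyl and 1-hydroxy-2-ene ring A (C1 epimers) | C#CC[C@]23CC(=O)CC[C@H]2[C@]1(COC3=O)C(O)C=CC(C)(C)[C@H]1CO[Si](c1ccccc1)(c1ccccc1)C(C)(C)C | intermediate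
26 | tetracyclic 16-methylidene 1,13-diol (5R,8S,9S,10S,13S; C1 epimers) | C=C1C[C@]23C[C@@]1(O)CC[C@H]2[C@]1(COC3=O)C(O)C=CC(C)(C)[C@H]1CO[Si](c1ccccc1)(c1ccccc1)C(C)(C)C | intermediate
27 | 16-methylidene 1,13,15-triol (C1 and C15 epimers) | C=C1C(O)[C@]23C[C@@]1(O)CC[C@H]2[C@]1(COC3=O)C(O)C=CC(C)(C)[C@H]1CO[Si](c1ccccc1)(c1ccccc1)C(C)(C)C | intermediate
28 | 13-hydroxy-1,15-dioxo-2,16-diene (bis-enone) | C=C1C(=O)[C@]23C[C@@]1(O)CC[C@H]2[C@]1(COC3=O)C(=O)C=CC(C)(C)[C@H]1CO[Si](c1ccccc1)(c1ccccc1)C(C)(C)C | intermediate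
29 | 6-O-tert-butyldiphenylsilyl ether of the target | C[C@H]1C(=O)[C@]23C[C@@]1(O)CC[C@H]2[C@]1(COC3=O)C(=O)C=CC(C)(C)[C@H]1CO[Si](c1ccccc1)(c1ccccc1)C(C)(C)C | intermediate
30 | CNP0533761.1: (5R,8S,9S,10S,13S,16R)-6,13-dihydroxy-1,15-dioxo-6,7-seco-kaur-2-ene 7,20-lactone | C[C@H]1C(=O)[C@]23C[C@@]1(O)CC[C@H]2[C@]1(COC3=O)C(=O)C=CC(C)(C)[C@H]1CO | target

**Totals**
Total step count: 19. Longest linear sequence: 16 steps (steps 1–5, 7, 8, 11–19).

**Steps most likely to fail**

Step 11. The cycloaddition may stall because C9 is neopentyl, and the sulfur-controlled regiochemistry may erode, giving the 12-oxygenated isomer. The fallback sets out from 15 and comes back at 25. Hosomi–Sakurai allylation (allyltrimethylsilane, TiCl4, CH2Cl2, −78 °C) adds an allyl group to C9 anti to C5 and gives the 9-allyl lactone ester F1. Alkylation of its C8 carbanion (K2CO3, chloroacetone, NaI) gives the 8-acetonyl compound F2. TBSOTf and Et3N convert the methyl ketone into the terminal silyl enol ether F3. Ring-closing metathesis with the second-generation Hoveyda–Grubbs catalyst (toluene, 80 °C) joins C12 to C13 and gives the cyclic silyl enol ether F4 with loss of ethylene. The conditions of step 12 remove the allyl ester and give the decarboxylated enol ether F5. LDA and propargyl bromide, as in step 13, give the 8-propargyl enol ether F6. The conditions of step 14 then give ketone 25, which is taken on with SmI2 as in step 15.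

Step 7. The fully substituted enolate may lose triethylsilanolate by β-elimination, or may fail to add to the bulky acceptor. The fallback sets out from 10 and comes back at 15. LDA with Me3SiCl present gives the trimethylsilyl dienol ether F7. Mukaiyama-type alkylation with HC(OMe)3 and BF3·OEt2 brings the small dimethoxycarbenium ion to C10 anti to the C5 side chain and gives the dimethyl acetal F8. 1 M HCl in THF cleaves the acetal and the triethylsilyl ether to the hydroxy aldehyde F9. Esterification of the C20 hydroxyl with monoallyl malonate (DCC, DMAP) gives the malonate ester F10. Piperidinium acetate then closes the lactone ring by intramolecular Knoevenagel condensation to 15; C10 is quaternary at this stage, so no β-elimination is possible.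

Step 18. Conjugate reduction may also touch the ring A enone, or over-reduction may occur. The fallback sets out from 26 and comes back at 29. Et3SiCl and imidazole silylate only the secondary C1 hydroxyl and give the C1 triethylsilyl ether F11. SeO2 with t-BuOOH gives the 15-alcohol F12. Dess–Martin oxidation gives the single enone F13. [(Ph3P)CuH]6 reduces this only enone to the 16R methyl ketone F14. AcOH–THF–H2O removes the triethylsilyl group to give the C1 allylic alcohol F15. MnO2 oxidises it to 29.

**Further compounds**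
F1 | step 11 | 9-allyl lactone ester (C8 epimers) | O=C1C=CC(C)(C)[C@@H](CO[Si](c2ccccc2)(c2ccccc2)C(C)(C)C)[C@@]13COC(=O)C(C(=O)OCC=C)[C@H]3CC=C
F2 | step 11 | 8-acetonyl compound (C8 epimers) | O=C1C=CC(C)(C)[C@@H](CO[Si](c2ccccc2)(c2ccccc2)C(C)(C)C)[C@@]13COC(=O)C(CC(C)=O)(C(=O)OCC=C)[C@H]3CC=C
F3 | step 11 | terminal silyl enol ether of F2 | O=C1C=CC(C)(C)[C@@H](CO[Si](c2ccccc2)(c2ccccc2)C(C)(C)C)[C@@]13COC(=O)C(CC(=C)O[Si](C)(C)C(C)(C)C)(C(=O)OCC=C)[C@H]3CC=C
F4 | step 11 | cyclic silyl enol ether with ring C closed (12-ene, 8-allyloxycarbonyl, C8 epimers) | C=CCOC(=O)C23CC(O[Si](C)(C)C(C)(C)C)=CC[C@H]2[C@]1(COC3=O)C(=O)C=CC(C)(C)[C@H]1CO[Si](c1ccccc1)(c1ccccc1)C(C)(C)C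
F5 | step 11 | decarboxylated cyclic silyl enol ether (C8–H epimers) | C23CC(O[Si](C)(C)C(C)(C)C)=CC[C@H]2[C@]1(COC3=O)C(=O)C=CC(C)(C)[C@H]1CO[Si](c1ccccc1)(c1ccccc1)C(C)(C)C
F6 | step 11 | 8-propargyl cyclic silyl enol ether | C#CC[C@]23CC(O[Si](C)(C)C(C)(C)C)=CC[C@H]2[C@]1(COC3=O)C(=O)C=CC(C)(C)[C@H]1CO[Si](c1ccccc1)(c1ccccc1)C(C)(C)C
F7 | step 7 | trimethylsilyl dienol ether of 10 | C[Si](C)(C)OC1=C(CO[Si](CC)(CC)CC)[C@H](CO[Si](c2ccccc2)(c2ccccc2)C(C)(C)C)C(C)(C)C=C1
F8 | step 7 | C10 dimethoxymethyl ketone | O=C1C=CC(C)(C)[C@@H](CO[Si](c2ccccc2)(c2ccccc2)C(C)(C)C)[C@]1(CO[Si](CC)(CC)CC)C(OC)OC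
F9 | step 7 | C10 formyl C20 hydroxy ketone | O=C1C=CC(C)(C)[C@@H](CO[Si](c2ccccc2)(c2ccccc2)C(C)(C)C)[C@]1(CO)C=O
F10 | step 7 | allyl malonate ester of F9 | O=C1C=CC(C)(C)[C@@H](CO[Si](c2ccccc2)(c2ccccc2)C(C)(C)C)[C@]1(COC(=O)CC(=O)OCC=C)C=O
F11 | step 18 | C1 triethylsilyl ether of 26 | C=C1C[C@]23C[C@@]1(O)CC[C@H]2[C@]1(COC3=O)C(O[Si](CC)(CC)CC)C=CC(C)(C)[C@H]1CO[Si](c1ccccc1)(c1ccccc1)C(C)(C)C
F12 | step 18 | 15-alcohol of F11 (C15 epimers) | C=C1C(O)[C@]23C[C@@]1(O)CC[C@H]2[C@]1(COC3=O)C(O[Si](CC)(CC)CC)C=CC(C)(C)[C@H]1CO[Si](c1ccccc1)(c1ccccc1)C(C)(C)C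
F13 | step 18 | 15-oxo-16-methylidene C1 silyl ether | C=C1C(=O)[C@]23C[C@@]1(O)CC[C@H]2[C@]1(COC3=O)C(O[Si](CC)(CC)CC)C=CC(C)(C)[C@H]1CO[Si](c1ccccc1)(c1ccccc1)C(C)(C)C
F14 | step 18 | 16R methyl 15-ketone C1 silyl ether | C[C@H]1C(=O)[C@]23C[C@@]1(O)CC[C@H]2[C@]1(COC3=O)C(O[Si](CC)(CC)CC)C=CC(C)(C)[C@H]1CO[Si](c1ccccc1)(c1ccccc1)C(C)(C)C
F15 | step 18 | C1 allylic alcohol corresponding to 29 | C[C@H]1C(=O)[C@]23C[C@@]1(O)CC[C@H]2[C@]1(COC3=O)C(O)C=CC(C)(C)[C@H]1CO[Si](c1ccccc1)(c1ccccc1)C(C)(C)C
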